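**Retrosynthetic overview**
1. Target 19 ⇐ Markovnikov hydration of the exocyclic alkene of spiro compound 18 (sets the last carbinol, C7').
2. 18 ⇐ Pd-catalysed intramolecular allylic C–H alkylation of the isopropenyl group of 17 by the trione CH; this closes the cyclohexane ring and creates the spiro quaternary centre.
3. 17 ⇐ Michael addition of acyl-trione 8 to the enantioenriched 2-methylene-3-isopropenylcyclopentanone 15, then methyl 1,2-addition.
4. 8 ⇐ methyl acetoacetate + prenyl bromide (Claisen/Dieckmann, then C-acetylation); 15 ⇐ cyclopent-2-enone (asymmetric conjugate addition, Mannich methylenation).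
5. Ring order: trione ring and cyclopentane first (separate branches), the spiro-bearing cyclohexane ring last.

Assumption: the ligand antipode written in step 5 is taken to be the one that gives the drawn configuration, and in step 10 whichever antipode gives 18 as drawn is meant (each to be confirmed by a first screen of both antipodes); enolised triones are drawn in the tautomer of the target SMILES.

**Branch A: acyl-trione 8**

Step 1
Reactants: 1 methyl acetoacetate; 2 prenyl bromide (2.3 equiv)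
Product: 3 methyl 2-acetyl-5-methyl-2-(3-methylbut-2-en-1-yl)hex-4-enoate
Conditions: K2CO3 (3 equiv), acetone, 56 °C
Reagents that add atoms: none
Why: Double C-alkylation of the β-keto ester (acetoacetic ester alkylation); the doubly activated carbon is the only acidic site and the allylic bromide alkylates at carbon, no stereocentre is formed.

Step 2
Reactants: 3 methyl 2-acetyl-5-methyl-2-(3-methylbut-2-en-1-yl)hex-4-enoate
Product: 5 methyl 2,2-bis(3-methylbut-2-en-1-yl)-3,5-dioxohexanoate, via lithium enolate 4 (not isolated)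
Conditions: LiN(i-Pr)2 (1.2 equiv), THF, −78 °C; then MeC(O)N(OMe)Me, −78 → 0 °C; aq. NH4Cl
Reagents that add atoms: N-methoxy-N-methylacetamide, CC(=O)N(C)OC
Why: Crossed Claisen-type acylation of the kinetic enolate (the methyl group is the only enolisable position of 3); the Weinreb-amide adduct stays as a chelate until work-up, so the new 1,3-diketone neither quenches the enolate nor is acylated again.

Step 3
Reactants: 5 methyl 2,2-bis(3-methylbut-2-en-1-yl)-3,5-dioxohexanoate
Product: 6 5-hydroxy-2,2-bis(3-methylbut-2-en-1-yl)cyclohex-4-ene-1,3-dione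
Conditions: LiN(i-Pr)2 (3 equiv), THF, −78 → 0 °C; then 1 M HCl
Reagents that add atoms: none
Why: Dieckmann-type (intramolecular Claisen) cyclisation of the 1,3-diketone dianion, whose terminal carbanion attacks the ester in a 6-ring closure; loss of methoxide and deprotonation to the trione enolate make it irreversible.

Step 4
Reactants: 6 5-hydroxy-2,2-bis(3-methylbut-2-en-1-yl)cyclohex-4-ene-1,3-dione
Product: 8 2-acetyl-3,5-dihydroxy-4,4-bis(3-methylbut-2-en-1-yl)cyclohexa-2,5-dien-1-one, via enol acetate 7 (not isolated)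
Conditions: AcOH (1.05 equiv), N,N'-dicyclohexylcarbodiimide, 4-(dimethylamino)pyridine (30 mol %), CH2Cl2, 23 °C
Reagents that add atoms: acetic acid, CC(=O)O
Why: Steglich-type O-acylation followed by 4-(dimethylamino)pyridine-mediated O-to-C acyl migration, the standard C-acylation of cyclic 1,3-diones; the two nucleophilic carbons of 6 are equivalent and the acidic triketone product resists a second acylation.

**Branch B: enone 15**

Step 5
Reactants: 9 cyclopent-2-en-1-one; 10 isopropenylmagnesium bromide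
Product: 12 trimethyl{[(3R)-3-(prop-1-en-2-yl)cyclopent-1-en-1-yl]oxy}silane, via magnesium enolate 11 (not isolated)
Conditions: CuBr·SMe2 (5 mol %), (R)-1-[(S)-2-(diphenylphosphino)ferrocenyl]ethyldicyclohexylphosphine (6 mol %), t-BuOMe, −78 °C; then Me3SiCl, Et3N, −78 → 0 °C
Reagents that add atoms: chlorotrimethylsilane, C[Si](C)(C)Cl
Why: Copper-catalysed asymmetric conjugate addition of a Grignard reagent; the chiral ferrocenyl diphosphine–copper complex selects the enone face and sets C3 (R), and silylation fixes the enolate regiochemistry at C1–C2.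

Step 6
Reactants: 12 trimethyl{[(3R)-3-(prop-1-en-2-yl)cyclopent-1-en-1-yl]oxy}silane
Product: 13 (2R,3R)-2-[(dimethylamino)methyl]-3-(prop-1-en-2-yl)cyclopentan-1-one
Conditions: CH2=NMe2+ I−, CH2Cl2, 0 → 23 °C; aq. NaHCO3
Reagents that add atoms: N,N-dimethylmethyleneiminium iodide, C=[N+](C)C.[I-]
Why: Mannich reaction of a silyl enol ether with a preformed iminium salt; the bond forms regiospecifically at C2 and anti to the C3 isopropenyl group, and the trans ketone is also the thermodynamic epimer.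

Step 7
Reactants: 13 (2R,3R)-2-[(dimethylamino)methyl]-3-(prop-1-en-2-yl)cyclopentan-1-one
Product: 14 N,N,N-trimethyl-1-[(1R,5R)-2-oxo-5-(prop-1-en-2-yl)cyclopentyl]methanaminium iodide
Conditions: MeI, Et2O, 23 °C; recrystallised (EtOH/Et2O)
Reagents that add atoms: iodomethane, CI
Why: Menshutkin quaternisation of the tertiary amine; the crystalline salt is recrystallised to raise the enantiomeric purity and stores the sensitive enone in latent form.

Step 8
Reactants: 14 N,N,N-trimethyl-1-[(1R,5R)-2-oxo-5-(prop-1-en-2-yl)cyclopentyl]methanaminium iodide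
Product: 15 (3S)-2-methylidene-3-(prop-1-en-2-yl)cyclopentan-1-one
Conditions: NaHCO3, CH2Cl2/H2O, 23 °C; used at once
Reagents that add atoms: none
Why: E1cB (Hofmann-type) elimination of the β-ammonium ketone under mild biphasic base, which frees the exocyclic enone without moving the double bond into the ring; C3 is untouched.

**Union and endgame**

Step 9
Reactants: 8 2-acetyl-3,5-dihydroxy-4,4-bis(3-methylbut-2-en-1-yl)cyclohexa-2,5-dien-1-one; 15 (3S)-2-methylidene-3-(prop-1-en-2-yl)cyclopentan-1-one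
Product: 17 2-acetyl-3,5-dihydroxy-6-{[(1S,2R,5R)-2-hydroxy-2-methyl-5-(prop-1-en-2-yl)cyclopentyl]methyl}-4,4-bis(3-methylbut-2-en-1-yl)cyclohexa-2,5-dien-1-one, via keto adduct 16 (not isolated)
Conditions: Et3N (5 mol %), THF, 23 °C; then CeCl3, MeMgBr (6 equiv each), THF, −78 → −30 °C; 0.5 M HCl, 0 °C
Reagents that add atoms: methylmagnesium bromide, C[Mg]Br
Why: Michael addition of the vinylogous-acid carbon C6 of 8 to the exocyclic enone (protonation gives the trans-2,3-disubstituted cyclopentanone), then organocerium (Imamoto) 1,2-addition: two equivalents of reagent turn the trione into an unreactive bis-enolate and methyl adds to the ketone face anti to the bulky C2 arm, giving the carbinol with OH cis to that arm.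

Step 10
Reactants: 17 2-acetyl-3,5-dihydroxy-6-{[(1S,2R,5R)-2-hydroxy-2-methyl-5-(prop-1-en-2-yl)cyclopentyl]methyl}-4,4-bis(3-methylbut-2-en-1-yl)cyclohexa-2,5-dien-1-one
Product: 18 (1R,3'R,3a'S,7a'R)-3-acetyl-3',4-dihydroxy-3'-methyl-7'-methylidene-5,5-bis(3-methylbut-2-en-1-yl)-1',2',3',3a',4',6',7',7a'-octahydrospiro[cyclohex-3-ene-1,5'-indene]-2,6-dione
Conditions: Pd(dba)2 (10 mol %), 1,1'-binaphthyl-2,2'-diyl N,N-bis(1-phenylethyl)phosphoramidite (12 mol %; the diastereomer with the axis unlike both benzylic centres, as the enantiomer that delivers the 1R spiro centre), 2,5-dimethyl-1,4-benzoquinone (1.5 equiv), toluene, 50 °C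
Reagents that add atoms: none
Why: Proposed new method: a zerovalent palladium–phosphoramidite–quinone complex binds the 1,1-disubstituted alkene and removes a methyl hydrogen by concerted proton/two-electron transfer, giving a 2-substituted η3-allyl complex of divalent palladium whose two CH2 termini are equivalent; the tethered carbon C6 attacks one terminus on the face opposite palladium in a 6-ring closure (O-attack would need an 8-ring and is reversible; the 3'-OH is trans to the allyl unit and cannot reach it) and the quinone returns palladium to the cycle; the bulky ligand sits beside the quadrant that becomes equatorial at the new spiro carbon, so the sp3 gem-diprenyl flank is pushed to the axial side (face of H-3a') and the flat acyl-enol flank takes the equatorial site, which sets the 1R quaternary centre; the closest known reactions are Pd/phosphoramidite/benzoquinone and Pd(OAc)2/bis-sulfoxide allylic C–H alkylations of monosubstituted terminal alkenes or allylarenes with 1,3-dicarbonyls and Tsuji–Trost spirocyclisations of allylic carbonates, none of which uses an isopropenyl C–H donor to close a spiro ring at a quaternary carbon.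

Step 11
Reactants: 18 (1R,3'R,3a'S,7a'R)-3-acetyl-3',4-dihydroxy-3'-methyl-7'-methylidene-5,5-bis(3-methylbut-2-en-1-yl)-1',2',3',3a',4',6',7',7a'-octahydrospiro[cyclohex-3-ene-1,5'-indene]-2,6-dione
Product: 19 (1R,3'R,3a'S,7'R,7a'R)-3-acetyl-3',4,7'-trihydroxy-3',7'-dimethyl-5,5-bis(3-methylbut-2-en-1-yl)-1',2',3',3a',4',6',7',7a'-octahydrospiro[cyclohex-3-ene-1,5'-indene]-2,6-dione (CNP0266834.2)
Conditions: Co(acac)2 (20 mol %), PhSiH3 (2 equiv), O2 (1 atm), THF, 0 °C; stopped at full conversion of 18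
Reagents that add atoms: dioxygen, O=O
Why: Mukaiyama hydration (metal-hydride hydrogen-atom transfer): the hydrogen atom adds to the CH2 terminus of the 1,1-disubstituted alkene faster than to the trisubstituted prenyl alkenes, and the tertiary radical is oxygenated on the face opposite the axial spiro carbonyl, giving the equatorial 7'R alcohol with its methyl group syn to that carbonyl.

**Compound list**
1 | methyl acetoacetate | CC(=O)CC(=O)OC | starting material
2 | prenyl bromide (1-bromo-3-methylbut-2-ene) | CC(C)=CCBr | starting material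
3 | methyl 2-acetyl-5-methyl-2-(3-methylbut-2-en-1-yl)hex-4-enoate | CC(=O)C(CC=C(C)C)(CC=C(C)C)C(=O)OC | intermediate
4 | lithium enolate of 3, methyl 2-[1-(lithiooxy)ethenyl]-5-methyl-2-(3-methylbut-2-en-1-yl)hex-4-enoate | [Li]OC(=C)C(CC=C(C)C)(CC=C(C)C)C(=O)OC | intermediate (not isolated)
5 | methyl 2,2-bis(3-methylbut-2-en-1-yl)-3,5-dioxohexanoate | CC(=O)CC(=O)C(CC=C(C)C)(CC=C(C)C)C(=O)OC | intermediate
6 | 5-hydroxy-2,2-bis(3-methylbut-2-en-1-yl)cyclohex-4-ene-1,3-dione | O=C1CC(O)=CC(=O)C1(CC=C(C)C)CC=C(C)C | intermediate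
7 | 3,5-dioxo-4,4-bis(3-methylbut-2-en-1-yl)cyclohex-1-en-1-yl acetate | CC(=O)OC1=CC(=O)C(CC=C(C)C)(CC=C(C)C)C(=O)C1 | intermediate (not isolated)
8 | 2-acetyl-3,5-dihydroxy-4,4-bis(3-methylbut-2-en-1-yl)cyclohexa-2,5-dien-1-one | CC(=O)C1=C(O)C(CC=C(C)C)(CC=C(C)C)C(O)=CC1=O | intermediate
9 | cyclopent-2-en-1-one | O=C1C=CCC1 | starting material
10 | isopropenylmagnesium bromide | CC(=C)[Mg]Br | starting material
11 | bromomagnesium (3R)-3-(prop-1-en-2-yl)cyclopent-1-en-1-olate | Br[Mg]OC1=C[C@@H](CC1)C(C)=C | intermediate (not isolated)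
12 | trimethyl{[(3R)-3-(prop-1-en-2-yl)cyclopent-1-en-1-yl]oxy}silane | C[Si](C)(C)OC1=C[C@@H](CC1)C(C)=C | intermediate
13 | (2R,3R)-2-[(dimethylamino)methyl]-3-(prop-1-en-2-yl)cyclopentan-1-one (trans) | CN(C)C[C@H]1[C@@H](CCC1=O)C(C)=C | intermediate
14 | N,N,N-trimethyl-1-[(1R,5R)-2-oxo-5-(prop-1-en-2-yl)cyclopentyl]methanaminium iodide | C[N+](C)(C)C[C@H]1[C@@H](CCC1=O)C(C)=C.[I-] | intermediate
15 | (3S)-2-methylidene-3-(prop-1-en-2-yl)cyclopentan-1-one | C=C1[C@@H](CCC1=O)C(C)=C | intermediate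
16 | 2-acetyl-3,5-dihydroxy-4,4-bis(3-methylbut-2-en-1-yl)-6-{[(1S,5R)-2-oxo-5-(prop-1-en-2-yl)cyclopentyl]methyl}cyclohexa-2,5-dien-1-one | CC(=O)C1=C(O)C(CC=C(C)C)(CC=C(C)C)C(O)=C(C[C@H]2[C@@H](CCC2=O)C(C)=C)C1=O | intermediate (not isolated)
17 | 2-acetyl-3,5-dihydroxy-6-{[(1S,2R,5R)-2-hydroxy-2-methyl-5-(prop-1-en-2-yl)cyclopentyl]methyl}-4,4-bis(3-methylbut-2-en-1-yl)cyclohexa-2,5-dien-1-one | CC(=O)C1=C(O)C(CC=C(C)C)(CC=C(C)C)C(O)=C(C[C@H]2[C@@H](CC[C@@]2(C)O)C(C)=C)C1=O | intermediate
18 | (1R,3'R,3a'S,7a'R)-3-acetyl-3',4-dihydroxy-3'-methyl-7'-methylidene-5,5-bis(3-methylbut-2-en-1-yl)-1',2',3',3a',4',6',7',7a'-octahydrospiro[cyclohex-3-ene-1,5'-indene]-2,6-dione (trans-fused) | CC(=O)C1=C(O)C(CC=C(C)C)(CC=C(C)C)C(=O)[C@]2(C[C@H]3[C@@H](CC[C@@]3(C)O)C(=C)C2)C1=O | intermediate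
19 | (1R,3'R,3a'S,7'R,7a'R)-3-acetyl-3',4,7'-trihydroxy-3',7'-dimethyl-5,5-bis(3-methylbut-2-en-1-yl)-1',2',3',3a',4',6',7',7a'-octahydrospiro[cyclohex-3-ene-1,5'-indene]-2,6-dione | CC(=O)C1=C(O)C(CC=C(C)C)(CC=C(C)C)C(=O)[C@]2(C[C@H]3[C@@H](CC[C@@]3(C)O)[C@](C)(O)C2)C1=O | target

**Totals**
Total step count: 11. Longest linear sequence: 7 steps (steps 1–4 then 9–11; the other branch, steps 5–8 then 9–11, is also 7).

**Three steps most likely to fail**

Step 10 (the new C–H spirocyclisation). Risks: no turnover with the hindered 1,1-disubstituted alkene, C–H cleavage at the ring methine or at a prenyl group, attack of an enol oxygen on a prenyl group, and weak control of the spiro centre. The fallback uses known chemistry, sets out from cyclopent-2-en-1-one 9 and comes back at 18. The allylic leaving group is built in from the start and the ring is closed by a Tsuji–Trost alkylation. 2-Bromoprop-2-en-1-ol is silylated (t-BuMe2SiCl, imidazole) to tert-butyl[(2-bromoprop-2-en-1-yl)oxy]dimethylsilane F1, and magnesium in THF converts it into {3-[(tert-butyldimethylsilyl)oxy]prop-1-en-2-yl}magnesium bromide F2. F2 takes the place of 10 under the conditions of steps 5 to 9. This gives in turn the bromomagnesium enolate F3, the silyl enol ether F4, the Mannich base F5, the methiodide F6, the enone F7, the keto adduct F8 (from 8, not isolated) and the carbinol F9. Bu4NF/AcOH then frees the allylic alcohol F10. Pd(PPh3)4 (5 mol %) with Et3B in THF at 50 °C ionises F10 to the same 2-substituted η3-allyl intermediate, and C6 closes the ring to 18, with water as the only by-product. The two spiro epimers are separable by chromatography, and a chiral diphosphine can replace PPh3 if the ratio is poor.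

Step 11 (hydration). Risks: competing hydrogen-atom transfer to the prenyl groups, or the wrong face at C7'. The fallback sets out from 18 and comes back at 19 by Brown oxymercuration–demercuration, which is known to hydrate a 1,1-disubstituted alkene in the presence of trisubstituted ones. Hg(OAc)2 (2.5 equiv) in THF/H2O at 0 °C gives the acetoxymercurio carbinol F11; water enters C7' from the equatorial face, away from the axial carbonyl. NaBH4 in aq. NaOH at 0 °C then replaces mercury by hydrogen to give 19.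

Step 9 (methyl addition next to an unprotected trione). Risks: low conversion through enolisation or aggregation of the polyanion, or a poor diastereomer ratio at the carbinol. The fallback sets out from 8 and 15 and comes back at 17. The keto adduct 16 is isolated and both enol hydroxyls are masked (Me3SiCl, Et3N, CH2Cl2) as the bis(trimethylsilyl) ether F12. MeLi/CeCl3 (1.5 equiv, THF, −78 °C) then meets a neutral, soluble ketone and gives the silylated carbinol F13. Citric acid in MeOH removes both silyl groups and returns 17.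

Further compounds
F1 | step 10 | tert-butyl[(2-bromoprop-2-en-1-yl)oxy]dimethylsilane | C=C(Br)CO[Si](C)(C)C(C)(C)C
F2 | step 10 | {3-[(tert-butyldimethylsilyl)oxy]prop-1-en-2-yl}magnesium bromide | C=C([Mg]Br)CO[Si](C)(C)C(C)(C)C
F3 | step 10 | bromomagnesium (3R)-3-{3-[(tert-butyldimethylsilyl)oxy]prop-1-en-2-yl}cyclopent-1-en-1-olate | Br[Mg]OC1=C[C@@H](CC1)C(=C)CO[Si](C)(C)C(C)(C)C
F4 | step 10 | tert-butyldimethyl({2-[(1R)-3-(trimethylsilyloxy)cyclopent-2-en-1-yl]prop-2-en-1-yl}oxy)silane | C[Si](C)(C)OC1=C[C@@H](CC1)C(=C)CO[Si](C)(C)C(C)(C)C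
F5 | step 10 | (2R,3R)-3-{3-[(tert-butyldimethylsilyl)oxy]prop-1-en-2-yl}-2-[(dimethylamino)methyl]cyclopentan-1-one | CN(C)C[C@H]1[C@@H](CCC1=O)C(=C)CO[Si](C)(C)C(C)(C)C
F6 | step 10 | 1-[(1R,5R)-5-{3-[(tert-butyldimethylsilyl)oxy]prop-1-en-2-yl}-2-oxocyclopentyl]-N,N,N-trimethylmethanaminium iodide | C[N+](C)(C)C[C@H]1[C@@H](CCC1=O)C(=C)CO[Si](C)(C)C(C)(C)C.[I-]
F7 | step 10 | (3S)-3-{3-[(tert-butyldimethylsilyl)oxy]prop-1-en-2-yl}-2-methylidenecyclopentan-1-one | C=C1[C@@H](CCC1=O)C(=C)CO[Si](C)(C)C(C)(C)C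
F8 | step 10 | 2-acetyl-6-{[(1S,5R)-5-{3-[(tert-butyldimethylsilyl)oxy]prop-1-en-2-yl}-2-oxocyclopentyl]methyl}-3,5-dihydroxy-4,4-bis(3-methylbut-2-en-1-yl)cyclohexa-2,5-dien-1-one | CC(=O)C1=C(O)C(CC=C(C)C)(CC=C(C)C)C(O)=C(C[C@H]2[C@@H](CCC2=O)C(=C)CO[Si](C)(C)C(C)(C)C)C1=O
F9 | step 10 | 2-acetyl-6-{[(1S,2R,5R)-5-{3-[(tert-butyldimethylsilyl)oxy]prop-1-en-2-yl}-2-hydroxy-2-methylcyclopentyl]methyl}-3,5-dihydroxy-4,4-bis(3-methylbut-2-en-1-yl)cyclohexa-2,5-dien-1-one | CC(=O)C1=C(O)C(CC=C(C)C)(CC=C(C)C)C(O)=C(C[C@H]2[C@@H](CC[C@@]2(C)O)C(=C)CO[Si](C)(C)C(C)(C)C)C1=O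
F10 | step 10 | 2-acetyl-3,5-dihydroxy-6-{[(1S,2R,5R)-2-hydroxy-5-(3-hydroxyprop-1-en-2-yl)-2-methylcyclopentyl]methyl}-4,4-bis(3-methylbut-2-en-1-yl)cyclohexa-2,5-dien-1-one | CC(=O)C1=C(O)C(CC=C(C)C)(CC=C(C)C)C(O)=C(C[C@H]2[C@@H](CC[C@@]2(C)O)C(=C)CO)C1=O
F11 | step 11 | (acetato){[(1R,3'R,3a'S,7'R,7a'R)-3-acetyl-3',4,7'-trihydroxy-3'-methyl-5,5-bis(3-methylbut-2-en-1-yl)-2,6-dioxo-1',2',3',3a',4',6',7',7a'-octahydrospiro[cyclohex-3-ene-1,5'-inden]-7'-yl]methyl}mercury | CC(=O)C1=C(O)C(CC=C(C)C)(CC=C(C)C)C(=O)[C@]2(C[C@H]3[C@@H](CC[C@@]3(C)O)[C@](C[Hg]OC(C)=O)(O)C2)C1=O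
F12 | step 9 | 2-acetyl-4,4-bis(3-methylbut-2-en-1-yl)-6-{[(1S,5R)-2-oxo-5-(prop-1-en-2-yl)cyclopentyl]methyl}-3,5-bis[(trimethylsilyl)oxy]cyclohexa-2,5-dien-1-one | CC(=O)C1=C(O[Si](C)(C)C)C(CC=C(C)C)(CC=C(C)C)C(O[Si](C)(C)C)=C(C[C@H]2[C@@H](CCC2=O)C(C)=C)C1=O
F13 | step 9 | 2-acetyl-6-{[(1S,2R,5R)-2-hydroxy-2-methyl-5-(prop-1-en-2-yl)cyclopentyl]methyl}-4,4-bis(3-methylbut-2-en-1-yl)-3,5-bis[(trimethylsilyl)oxy]cyclohexa-2,5-dien-1-one | CC(=O)C1=C(O[Si](C)(C)C)C(CC=C(C)C)(CC=C(C)C)C(O[Si](C)(C)C)=C(C[C@H]2[C@@H](CC[C@@]2(C)O)C(C)=C)C1=O
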